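The route disconnects the two phenolic C–O bonds that lie ortho to the acetyl groups: C6–O on ring A (the ring without C-methyl) and C6'–O on ring B. In the target each acetyl-bearing carbon (C1, C1') is flanked by OMe (C2, C2') and by OH (C6, C6'), so each ketone can direct palladium to exactly one C–H. A single two-fold Pd-catalysed, ketone-directed C–H hydroxylation therefore raises both rings from the resorcinol to the phloroglucinol oxidation pattern. Its precursor is the diacetate of a diarylmethane made by joining two 4-hydroxy-2-methoxyacetophenones through a CH2 bridge (C5 of ring A to C3' of ring B) by quinone methide alkylation.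

Key step: step 8

Atom labels (both rings numbered as acetophenones): ring A C1 acetyl, C2 OMe, C3 H, C4 OH, C5 CH2 bridge, C6 OH; ring B C1' acetyl, C2' OMe, C3' CH2 bridge, C4' OH, C5' CH3, C6' OH. The target has no stereocentre, so no step has to control configuration; compounds 1 and 7 and all reagents are taken to be commercial.

Step 1
Reactants: 1 4-methylresorcinol (4-methylbenzene-1,3-diol)
Product: 2 1-(2,4-dihydroxy-5-methylphenyl)ethan-1-one
Conditions: AcOH, ZnCl2, 140 °C
Reagents that add atoms: acetic acid, CC(=O)O
Why: Nencki reaction (Friedel–Crafts-type C-acylation of a resorcinol by AcOH/ZnCl2): the position para to one hydroxyl and ortho to the other is acylated, and with C4 of the resorcinol blocked by methyl this is a single site, so 2 should form as one regioisomer.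

Step 2
Reactants: 2 1-(2,4-dihydroxy-5-methylphenyl)ethan-1-one
Product: 3 1-[4-(benzyloxy)-2-hydroxy-5-methylphenyl]ethan-1-one
Conditions: BnBr (1.05 equiv), K2CO3, acetone, reflux
Reagents that add atoms: benzyl bromide, BrCc1ccccc1
Why: Williamson ether synthesis: the C2 hydroxyl is held in a hydrogen bond to the acetyl carbonyl and is much less nucleophilic, so one equivalent of benzyl bromide should alkylate only the C4 phenol.

Step 3
Reactants: 3 1-[4-(benzyloxy)-2-hydroxy-5-methylphenyl]ethan-1-one
Product: 4 1-[4-(benzyloxy)-2-methoxy-5-methylphenyl]ethan-1-one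
Conditions: MeI (excess), K2CO3, DMF, 50 °C
Reagents that add atoms: iodomethane, CI
Why: Williamson ether synthesis under more forcing conditions: with the C4 oxygen capped, excess MeI in DMF should methylate the chelated C2 phenol, K2CO3 being too weak a base to enolise the ketone.

Step 4
Reactants: 4 1-[4-(benzyloxy)-2-methoxy-5-methylphenyl]ethan-1-one
Product: 5 1-(4-hydroxy-2-methoxy-5-methylphenyl)ethan-1-one
Conditions: H2 (1 atm), 10% Pd/C, EtOAc, rt
Reagents that add atoms: none
Why: Catalytic hydrogenolysis of the benzyl ether: the O–CH2Ph bond is cleaved at 1 atm and room temperature, conditions under which the donor-substituted aryl ketone should not be reduced if the reaction is stopped after one equivalent of H2.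

Step 5
Reactants: 5 1-(4-hydroxy-2-methoxy-5-methylphenyl)ethan-1-one
Product: 6 1-{3-[(dimethylamino)methyl]-4-hydroxy-2-methoxy-5-methylphenyl}ethan-1-one
Conditions: CH2(NMe2)2 (1.3 equiv), 1,4-dioxane, reflux
Reagents that add atoms: bis(dimethylamino)methane, CN(C)CN(C)C
Why: Mannich aminomethylation of a phenol with a preformed aminal: C3 is the only free position ortho to the phenol (C5 carries the methyl group, C6 is meta to it), and the neutral, amine-rich medium should keep the acetyl CH3 from reacting.

Step 6
Reactants: 6 1-{3-[(dimethylamino)methyl]-4-hydroxy-2-methoxy-5-methylphenyl}ethan-1-one and 7 1-(4-hydroxy-2-methoxyphenyl)ethan-1-one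
Product: 9 1-{5-[(3-acetyl-6-hydroxy-2-methoxy-5-methylphenyl)methyl]-4-hydroxy-2-methoxyphenyl}ethan-1-one, via ortho-quinone methide 8 (not isolated)
Conditions: 7 (3 equiv), DMF, 120 °C
Reagents that add atoms: none
Why: The Mannich base, a para-acylphenol that exists largely as its ammonium phenoxide, should lose dimethylamine on heating to give ortho-quinone methide 8, which the phenoxide of 7 traps by conjugate addition (Friedel–Crafts-type ortho C-alkylation) at C5, the position ortho to the phenol and para to OMe that is not crowded by the methoxy group, while the excess of 7 holds back a second alkylation and rearomatisation makes the C–C bond formation irreversible.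

Step 7
Reactants: 9 1-{5-[(3-acetyl-6-hydroxy-2-methoxy-5-methylphenyl)methyl]-4-hydroxy-2-methoxyphenyl}ethan-1-one
Product: 10 4-acetyl-2-{[3-acetyl-6-(acetyloxy)-2-methoxy-5-methylphenyl]methyl}-5-methoxyphenyl acetate
Conditions: Ac2O, pyridine, DMAP (cat.), CH2Cl2, rt
Reagents that add atoms: acetic anhydride, CC(=O)OC(C)=O
Why: DMAP-catalysed O-acylation: neither phenol of 9 is hydrogen-bonded to a ketone, so both, including the ortho,ortho-disubstituted one on ring B, should be acetylated.

Step 8
Reactants: 10 4-acetyl-2-{[3-acetyl-6-(acetyloxy)-2-methoxy-5-methylphenyl]methyl}-5-methoxyphenyl acetate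
Product: 12 4-acetyl-2-{[3-acetyl-6-(acetyloxy)-4-hydroxy-2-methoxy-5-methylphenyl]methyl}-3-hydroxy-5-methoxyphenyl acetate, via bis(trifluoroacetate) 11 (not isolated)
Conditions: Pd(OAc)2 (20 mol %), K2S2O8 (5 equiv), CF3CO2H/(CF3CO)2O (9:1), 50 °C; then H2O
Reagents that add atoms: trifluoroacetic acid, OC(=O)C(F)(F)F (its carboxylate oxygen becomes each new phenolic oxygen)
Why: The acetyl oxygen of each ring binds divalent palladium, and carboxylate-assisted concerted metalation–deprotonation at the single ortho C–H (C6–H on ring A, C6'–H on ring B) gives a five-membered palladacycle, which persulfate oxidises to a tetravalent palladium trifluoroacetate; C–O reductive elimination then gives the aryl trifluoroacetate (11), which water cleaves on work-up. This is the established ketone-directed ortho C–H hydroxylation of aryl ketones with Pd(OAc)2 and K2S2O8 or PhI(OCOCF3)2 in CF3CO2H, applied here at two sites of one substrate. No ring of the product is closed and no stereocentre is created. The step needs oxidation at C6–H and C6'–H only, and not at the doubly benzylic CH2, at C3–H of ring A or at the arene rings: the OMe groups at C2 and C2' leave each ketone a single palladation site, the two aryl acetates lower the electron density of both rings, and trifluoroacetylation in the flask shields each new phenol from over-oxidation. K2S2O8 is chosen over PhI(OCOCF3)2 because the iodine reagent can oxidise alkoxyarenes without the help of palladium.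

Step 9
Reactants: 12 4-acetyl-2-{[3-acetyl-6-(acetyloxy)-4-hydroxy-2-methoxy-5-methylphenyl]methyl}-3-hydroxy-5-methoxyphenyl acetate
Product: 13 1-{3-[(3-acetyl-2,6-dihydroxy-4-methoxyphenyl)methyl]-4,6-dihydroxy-2-methoxy-5-methylphenyl}ethan-1-one
Conditions: HCl (1.25 M in MeOH), 40 °C
Reagents that add atoms: none
Why: Acid-catalysed transesterification of the two aryl acetates with methanol (methyl acetate is lost); an acid is preferred to carbonate because phenoxides of methylene-bridged acylphloroglucinols are prone to cleavage and scrambling at the CH2 bridge and to air oxidation, while the aryl methyl ethers and chelated ketones should be inert.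

Compound list
1 | 4-methylresorcinol (4-methylbenzene-1,3-diol) | Cc1ccc(O)cc1O | starting material
2 | 1-(2,4-dihydroxy-5-methylphenyl)ethan-1-one | CC(=O)c1cc(C)c(O)cc1O | intermediate
3 | 1-[4-(benzyloxy)-2-hydroxy-5-methylphenyl]ethan-1-one | CC(=O)c1cc(C)c(OCc2ccccc2)cc1O | intermediate
4 | 1-[4-(benzyloxy)-2-methoxy-5-methylphenyl]ethan-1-one | COc1cc(OCc2ccccc2)c(C)cc1C(C)=O | intermediate
5 | 1-(4-hydroxy-2-methoxy-5-methylphenyl)ethan-1-one | COc1cc(O)c(C)cc1C(C)=O | intermediate
6 | 1-{3-[(dimethylamino)methyl]-4-hydroxy-2-methoxy-5-methylphenyl}ethan-1-one | COc1c(CN(C)C)c(O)c(C)cc1C(C)=O | intermediate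
7 | 1-(4-hydroxy-2-methoxyphenyl)ethan-1-one | COc1cc(O)ccc1C(C)=O | starting material
8 | 4-acetyl-3-methoxy-6-methyl-2-methylidenecyclohexa-3,5-dien-1-one (ortho-quinone methide of ring B) | C=C1C(=O)C(C)=CC(C(C)=O)=C1OC | intermediate
9 | 1-{5-[(3-acetyl-6-hydroxy-2-methoxy-5-methylphenyl)methyl]-4-hydroxy-2-methoxyphenyl}ethan-1-one | COc1cc(O)c(Cc2c(O)c(C)cc(C(C)=O)c2OC)cc1C(C)=O | intermediate
10 | 4-acetyl-2-{[3-acetyl-6-(acetyloxy)-2-methoxy-5-methylphenyl]methyl}-5-methoxyphenyl acetate | COc1cc(OC(C)=O)c(Cc2c(OC(C)=O)c(C)cc(C(C)=O)c2OC)cc1C(C)=O | intermediate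
11 | 4-acetyl-2-{[3-acetyl-6-(acetyloxy)-2-methoxy-5-methyl-4-(trifluoroacetoxy)phenyl]methyl}-5-methoxy-3-(trifluoroacetoxy)phenyl acetate | COc1cc(OC(C)=O)c(Cc2c(OC(C)=O)c(C)c(OC(=O)C(F)(F)F)c(C(C)=O)c2OC)c(OC(=O)C(F)(F)F)c1C(C)=O | intermediate
12 | 4-acetyl-2-{[3-acetyl-6-(acetyloxy)-4-hydroxy-2-methoxy-5-methylphenyl]methyl}-3-hydroxy-5-methoxyphenyl acetate | COc1cc(OC(C)=O)c(Cc2c(OC(C)=O)c(C)c(O)c(C(C)=O)c2OC)c(O)c1C(C)=O | intermediate
13 | 1-{3-[(3-acetyl-2,6-dihydroxy-4-methoxyphenyl)methyl]-4,6-dihydroxy-2-methoxy-5-methylphenyl}ethan-1-one | COc1cc(O)c(Cc2c(O)c(C)c(O)c(C(C)=O)c2OC)c(O)c1C(C)=O | target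

Total step count: 9. Longest linear sequence: 9 steps (1 to 13); 7 is a commercial building block that enters at step 6.

Steps most likely to fail

Step 8. What may go wrong: palladation may be slow at two C–H bonds that each sit between the acetyl group and a second substituent. Oxidation of the doubly benzylic CH2 or of the alkoxyarene rings by persulfate could then take over, or the reaction could stall after the first hydroxylation. Fallback (sets out from 9, returns at 13): the ketones are exchanged for stronger nitrogen directing groups and a milder oxidant is used in a non-fluorinated acid. Bisphenol 9 with NH2OH·HCl and NaOAc in EtOH at 70 °C should give the bis[(E)-oxime] F1. In AcOH/Ac2O both phenols and both oximes should be acetylated in the flask to the diacetate bis(O-acetyl oxime) F2. Pd(OAc)2 (10 mol %) with PhI(OAc)2 at 80–100 °C in the same medium (oxime-directed ortho C–H acetoxylation) should then give the C6,C6'-diacetoxylated bis(O-acetyl oxime) F3. NaHSO3 in aqueous EtOH at 80 °C, applied before any base so that no phenoxide can close onto the oxime nitrogen, should return both ketones as the tetraacetate diketone F4. The HCl/MeOH conditions of step 9 should then release the target 13.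

Step 6. What may go wrong: the quinone methide may attack C3 or the oxygen of 7 instead of C5, the product may be alkylated a second time, or the quinone methide may self-condense. Fallback (sets out from 7 and 5, returns at 9): the roles of the two rings are exchanged. Aminomethylation of 7 with CH2(NMe2)2 in refluxing 1,4-dioxane should give the C5 Mannich base 1-{5-[(dimethylamino)methyl]-4-hydroxy-2-methoxyphenyl}ethan-1-one F5. Any C3 isomer is removed at this monomer stage, where the two are told apart by whether the two aromatic protons are coupled. Heating F5 with an excess of phenol 5 in DMF should generate the ring A ortho-quinone methide F6. Phenol 5 can capture it only at C3', its single free position ortho to the phenol, and the product is 9.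

Step 5. What may go wrong: substitution at C3' may be sluggish, because this position is crowded between OMe and OH on a para-acylphenol of low nucleophilicity, or aminomethylation may occur at the acetyl CH3. Fallback (sets out from 5, returns at 9 through 8): Blanc chloromethylation of 5 with paraformaldehyde in conc. HCl at 40–50 °C is an acid-mediated electrophilic substitution at the same single ortho site, of the kind used on para-hydroxyacetophenones. It should give the benzylic chloride 1-[3-(chloromethyl)-4-hydroxy-2-methoxy-5-methylphenyl]ethan-1-one F7. With 7 (3 equiv) and K2CO3 in DMF, F7 should lose HCl at room temperature to give quinone methide 8, and warming as in step 6 should carry it on to 9.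

Further compounds
F1 | step 8 | bis[(E)-oxime] of 9: 2-({2-hydroxy-5-[(1E)-1-(hydroxyimino)ethyl]-4-methoxyphenyl}methyl)-4-[(1E)-1-(hydroxyimino)ethyl]-3-methoxy-6-methylphenol | COc1cc(O)c(Cc2c(O)c(C)cc(/C(C)=N/O)c2OC)cc1/C(C)=N/O
F2 | step 8 | diacetate bis(O-acetyl oxime): F1 with both phenols as OAc and both oximes as (E)-C(CH3)=N–OAc | COc1cc(OC(C)=O)c(Cc2c(OC(C)=O)c(C)cc(/C(C)=N/OC(C)=O)c2OC)cc1/C(C)=N/OC(C)=O
F3 | step 8 | C6,C6'-diacetoxylated bis(O-acetyl oxime): F2 with an additional OAc at C6 of ring A and at C6' of ring B | COc1cc(OC(C)=O)c(Cc2c(OC(C)=O)c(C)c(OC(C)=O)c(/C(C)=N/OC(C)=O)c2OC)c(OC(C)=O)c1/C(C)=N/OC(C)=O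
F4 | step 8 | tetraacetate diketone: 4-acetyl-2-{[3-acetyl-4,6-bis(acetyloxy)-2-methoxy-5-methylphenyl]methyl}-5-methoxy-1,3-phenylene diacetate | COc1cc(OC(C)=O)c(Cc2c(OC(C)=O)c(C)c(OC(C)=O)c(C(C)=O)c2OC)c(OC(C)=O)c1C(C)=O
F5 | step 6 | 1-{5-[(dimethylamino)methyl]-4-hydroxy-2-methoxyphenyl}ethan-1-one | COc1cc(O)c(CN(C)C)cc1C(C)=O
F6 | step 6 | 4-acetyl-3-methoxy-6-methylidenecyclohexa-2,4-dien-1-one (ortho-quinone methide of ring A) | C=C1C=C(C(C)=O)C(OC)=CC1=O
F7 | step 5 | 1-[3-(chloromethyl)-4-hydroxy-2-methoxy-5-methylphenyl]ethan-1-one | COc1c(CCl)c(O)c(C)cc1C(C)=O
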